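**Retrosynthetic overview**
1. Target 18 comes from its silyl ether 17. Ring B of 17 is cut at C6–C7 and C9–C10 into the ring A synthon 9 and enal 13, which is nerol oxidised at its (E)-methyl group.
2. Enabling feature: in ring A, C10 is the β-carbon of the C2 ketone. A tertiary C10 radical can therefore be released by oxidative cleavage of the C2–C10 bond of a 1-silyloxybicyclo[3.1.0]hexane, which at the same time expands a cyclopentane into ring A. C7 is an allylic carbinol (C6 alkylzinc + aldehyde), and the (E)-C8(CH3)=C9 alkene then lies 1,5 to the radical for 6-endo closure and loss of a C17 hydrogen.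
3. Synthon 9 comes from Simmons–Smith cyclopropanation (C1) of the silyl enol ether of cyclopentanone 7. Ketone 7 comes from acetyl iodide opening of a temporary tetrahydrofuran (gives C6–I and C19–OAc), after hydrogenation (C5) of the enone from an asymmetric Pauson–Khand reaction of enyne 4 (sets C4; CO becomes C2).
4. Ring order: tetrahydrofuran and cyclopentenone together (step 2); tetrahydrofuran opened (step 4); cyclopropane (step 6); ring A by ring expansion and ring B by radical cyclisation in one operation (step 10).

Key step: step 10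

Remark on locants: C1–C20 are labdane locants of the target. C2 is the ketone carbon; C4 is the quaternary carbon with CH3 (C18) and CH2OAc (C19); C5 and C10 are the ring-fusion carbons (C10 carries CH3 = C20); C7 is the carbinol carbon; C8 carries the exocyclic CH2 (C17); C9 carries the side chain C11–C16.

Assumption: (S)-BINAP is taken to give (3aS)-5 and (+)-MIB to give the (7R)-carbinol; if either facial sense proves opposite, the antipodal ligand is used and nothing else changes.

**Route**

Step 1
Reactants: 1 2-methylprop-2-en-1-ol; 2 1-bromobut-2-yne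
Product: 4 1-[(2-methylprop-2-en-1-yl)oxy]but-2-yne, via sodium 2-methylprop-2-en-1-olate 3 (not isolated)
Conditions: NaH, THF, 0 °C; then 2, Bu4NI (cat.), rt
Reagents that add atoms: none
Why: Williamson ether synthesis, in which the alkoxide displaces the primary propargylic bromide by SN2; no stereocentre is formed.

Step 2
Reactants: 4 1-[(2-methylprop-2-en-1-yl)oxy]but-2-yne
Product: 5 (3aS)-3a,6-dimethyl-3a,4-dihydro-1H-cyclopenta[c]furan-5(3H)-one
Conditions: [Rh(CO)2Cl]2 (3 mol%), (S)-BINAP (9 mol%), AgOTf (12 mol%), CO (1 atm), THF, 90 °C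
Reagents that add atoms: carbon monoxide [C-]#[O+]
Why: Catalytic asymmetric intramolecular Pauson–Khand reaction of an oxygen-tethered 1,6-enyne; the tether fixes the regiochemistry and the cationic monovalent rhodium–BINAP complex selects one face of the 1,1-disubstituted alkene, so the quaternary carbon (later C4) is set by the ligand.

Step 3
Reactants: 5 (3aS)-3a,6-dimethyl-3a,4-dihydro-1H-cyclopenta[c]furan-5(3H)-one
Product: 6 (3aS,6S,6aR)-3a,6-dimethylhexahydro-1H-cyclopenta[c]furan-5-one
Conditions: H2 (3 atm), Pd/C (10%), EtOAc, rt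
Reagents that add atoms: none
Why: Heterogeneous syn-hydrogenation of the enone C=C; only the cis-fused bicyclo[3.3.0] skeleton is unstrained, so hydrogen enters the ring-fusion carbon (later C5) on the face of the angular methyl and the two CH2O arms (later C6 and C19) end up cis, while the α-methyl centre is of no consequence because it becomes sp2 in step 5.

Step 4
Reactants: 6 (3aS,6S,6aR)-3a,6-dimethylhexahydro-1H-cyclopenta[c]furan-5-one
Product: 7 [(1S,2R,3S)-2-(iodomethyl)-1,3-dimethyl-4-oxocyclopentyl]methyl acetate
Conditions: AcCl, NaI, MeCN, 0 °C → rt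
Reagents that add atoms: acetyl chloride CC(=O)Cl; sodium iodide [Na+].[I-]
Why: Ether cleavage by acetyl iodide formed in situ; the O-acylated oxonium ion is opened by iodide in an SN2 step at the CH2 on the tertiary ring carbon and not at the neopentyl CH2, which places iodide on C6 and acetate on C19 without touching a stereocentre.

Step 5
Reactants: 7 [(1S,2R,3S)-2-(iodomethyl)-1,3-dimethyl-4-oxocyclopentyl]methyl acetate
Product: 8 [(1S,5S)-5-(iodomethyl)-1,4-dimethyl-3-(triethylsilyloxy)cyclopent-3-en-1-yl]methyl acetate
Conditions: Et3SiCl, NaI, Et3N, MeCN, rt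
Reagents that add atoms: chlorotriethylsilane CC[Si](CC)(CC)Cl
Why: Thermodynamically controlled enol silylation (Et3SiI in situ, reversible enolisation) should favour the tetrasubstituted enol ether towards the methyl-bearing α-carbon, helped by relief of the cis-1,2 strain between CH3 and CH2I.

Step 6
Reactants: 8 [(1S,5S)-5-(iodomethyl)-1,4-dimethyl-3-(triethylsilyloxy)cyclopent-3-en-1-yl]methyl acetate
Product: 9 [(1R,2S,3S,5R)-2-(iodomethyl)-1,3-dimethyl-5-(triethylsilyloxy)bicyclo[3.1.0]hexan-3-yl]methyl acetate
Conditions: Et2Zn, CH2I2, CH2Cl2, 0 °C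
Reagents that add atoms: diiodomethane ICI
Why: Simmons–Smith cyclopropanation of the electron-rich silyl enol ether; the CH2 (later C1) should add anti to the neighbouring CH2I group, but both new stereocentres are erased in step 10, so the facial outcome does not matter.

Step 7
Reactants: 10 nerol, (2Z)-3,7-dimethylocta-2,6-dien-1-ol
Product: 11 tert-butyl{[(2Z)-3,7-dimethylocta-2,6-dien-1-yl]oxy}dimethylsilane
Conditions: TBSCl, imidazole, CH2Cl2, rt
Reagents that add atoms: tert-butyl(chloro)dimethylsilane CC(C)(C)[Si](C)(C)Cl
Why: Standard silylation of the primary allylic alcohol; the (Z)-alkene is untouched.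

Step 8
Reactants: 11 tert-butyl{[(2Z)-3,7-dimethylocta-2,6-dien-1-yl]oxy}dimethylsilane
Product: 12 (2E,6Z)-8-[(tert-butyldimethylsilyl)oxy]-2,6-dimethylocta-2,6-dien-1-ol
Conditions: SeO2 (0.3 equiv), t-BuOOH, salicylic acid (cat.), CH2Cl2, 0 °C → rt
Reagents that add atoms: selenium dioxide O=[Se]=O (oxygen carrier); tert-butyl hydroperoxide CC(C)(C)OO (terminal oxygen source)
Why: SeO2 allylic oxidation (ene reaction, then [2,3]-sigmatropic shift) attacks the more electron-rich terminal trisubstituted alkene at its (E)-methyl group and gives the (E)-allylic alcohol, while the alkene next to the silyloxymethyl group is deactivated.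

Step 9
Reactants: 12 (2E,6Z)-8-[(tert-butyldimethylsilyl)oxy]-2,6-dimethylocta-2,6-dien-1-ol
Product: 13 (2E,6Z)-8-[(tert-butyldimethylsilyl)oxy]-2,6-dimethylocta-2,6-dienal
Conditions: MnO2, CH2Cl2, rt
Reagents that add atoms: none
Why: Chemoselective allylic oxidation with MnO2 should give the conjugated aldehyde without E/Z isomerisation; any aldehyde already formed in step 8 converges here.

Step 10
Reactants: 9 [(1R,2S,3S,5R)-2-(iodomethyl)-1,3-dimethyl-5-(triethylsilyloxy)bicyclo[3.1.0]hexan-3-yl]methyl acetate; 13 (2E,6Z)-8-[(tert-butyldimethylsilyl)oxy]-2,6-dimethylocta-2,6-dienal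
Product: 17 (4S,5R,7R,9R,10S)-15-[(tert-butyldimethylsilyl)oxy]-7-hydroxy-2-oxolabda-8(17),13(Z)-dien-19-yl acetate, via alkylzinc iodide 14 (not isolated), via alkyl(trimethylsilylmethyl)zinc 15 (not isolated), via zinc alkoxide of the C7 carbinol 16 (not isolated)
Conditions: Zn, LiCl, THF, 40 °C; Me3SiCH2Li, −78 °C; 13, (+)-MIB (5 mol%), TEEDA, toluene, 0 °C; then Fe(NO3)3·9H2O (2.2 equiv), Cu(OAc)2 (1 equiv), DMF, 0 °C → rt, one flask
Reagents that add atoms: none
Why: Proposed new method: the sequence is unprecedented as one operation, but each event has a close model: zinc insertion and ligand exchange give 15, which under (+)-3-exo-morpholinoisoborneol catalysis should add 1,2 to enal 13 on one face only (closest known reaction: amino-alcohol-catalysed enantioselective addition of functionalised alkylzincs to enals), forming C6–C7 and setting C7 (R) by the catalyst; in the same flask Fe(NO3)3 should oxidise the silyloxycyclopropane of 16 to a radical cation that loses the silyl group and breaks the internal C2–C10 bond, the one that leads to a tertiary radical, turning the cyclopentane into the ring A cyclohexanone with a β-keto radical at C10 (closest known reaction: ring expansion of 1-silyloxybicyclo[n.1.0]alkanes by trivalent iron salts and its radical cyclisation variants). Ring A thus arises by one-carbon ring expansion, and ring B closes by 6-endo-trig attack of the C10 radical on C9 of the (E)-trisubstituted alkene, forming C9–C10; the 5-exo mode is disfavoured because it would join two fully substituted carbons. The tertiary C8 radical is then oxidised by Cu(OAc)2 through an alkylcopper species that loses the most accessible β-hydrogen, that of the methyl group, to give the exocyclic C8=C17 alkene (closest known reaction: Mn(OAc)3/Cu(OAc)2 oxidative polyene cyclisation ending in exocyclic alkenes). C10 and C9 are set in a chair–chair transition state: the C5–C6 bond, fixed in 9, is equatorial on ring A and the new bond enters equatorially, which makes the C10 methyl axial and the ring fusion trans, the (E)-alkene geometry places C11 equatorial, and the C7 oxygen lies axial where it avoids allylic strain with the C8 methyl. The step needs cyclisation to outrun direct oxidation of the C10 radical, and copper oxidation to outrun a second cyclisation of the C8 radical onto the C13=C14 alkene; the 1,5 preorganisation of radical and alkene should secure the first, and a full equivalent of Cu(OAc)2, held near C8 by the neighbouring C7 hydroxyl, the second.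

Step 11
Reactants: 17 (4S,5R,7R,9R,10S)-15-[(tert-butyldimethylsilyl)oxy]-7-hydroxy-2-oxolabda-8(17),13(Z)-dien-19-yl acetate
Product: 18 (4S,5R,7R,9R,10S)-7,15-dihydroxy-2-oxolabda-8(17),13(Z)-dien-19-yl acetate
Conditions: HF·pyridine, pyridine, THF, 0 °C
Reagents that add atoms: none
Why: Fluoride cleavage of the primary allylic silyl ether under buffered conditions; the neopentyl acetate, the ketone, the axial allylic alcohol and both alkenes should be inert, and no stereocentre is affected.

**Compound list**
1 | 2-methylprop-2-en-1-ol | C=C(C)CO | starting material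
2 | 1-bromobut-2-yne | CC#CCBr | starting material
3 | sodium 2-methylprop-2-en-1-olate | C=C(C)C[O-].[Na+] | intermediate
4 | 1-[(2-methylprop-2-en-1-yl)oxy]but-2-yne | C=C(C)COCC#CC | intermediate
5 | (3aS)-3a,6-dimethyl-3a,4-dihydro-1H-cyclopenta[c]furan-5(3H)-one | CC1=C2COC[C@@]2(C)CC1=O | intermediate
6 | (3aS,6S,6aR)-3a,6-dimethylhexahydro-1H-cyclopenta[c]furan-5-one (cis-fused) | O=C1[C@@H](C)[C@H]2COC[C@@]2(C)C1 | intermediate
7 | [(1S,2R,3S)-2-(iodomethyl)-1,3-dimethyl-4-oxocyclopentyl]methyl acetate (CH2I cis to CH2OAc) | O=C1[C@@H](C)[C@@H](CI)[C@@](C)(COC(C)=O)C1 | intermediate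
8 | [(1S,5S)-5-(iodomethyl)-1,4-dimethyl-3-(triethylsilyloxy)cyclopent-3-en-1-yl]methyl acetate | CC[Si](CC)(CC)OC1=C(C)[C@@H](CI)[C@@](C)(COC(C)=O)C1 | intermediate
9 | [(1R,2S,3S,5R)-2-(iodomethyl)-1,3-dimethyl-5-(triethylsilyloxy)bicyclo[3.1.0]hexan-3-yl]methyl acetate (cyclopropane CH2 anti to CH2I) | CC[Si](CC)(CC)O[C@@]12C[C@]1(C)[C@@H](CI)[C@@](C)(COC(C)=O)C2 | intermediate
10 | nerol, (2Z)-3,7-dimethylocta-2,6-dien-1-ol | CC(C)=CCC/C(C)=C\CO | starting material
11 | tert-butyl{[(2Z)-3,7-dimethylocta-2,6-dien-1-yl]oxy}dimethylsilane | CC(C)=CCC/C(C)=C\CO[Si](C)(C)C(C)(C)C | intermediate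
12 | (2E,6Z)-8-[(tert-butyldimethylsilyl)oxy]-2,6-dimethylocta-2,6-dien-1-ol | OC/C(C)=C/CC/C(C)=C\CO[Si](C)(C)C(C)(C)C | intermediate
13 | (2E,6Z)-8-[(tert-butyldimethylsilyl)oxy]-2,6-dimethylocta-2,6-dienal | O=C/C(C)=C/CC/C(C)=C\CO[Si](C)(C)C(C)(C)C | intermediate
14 | {[(1R,2S,3S,5R)-3-(acetoxymethyl)-1,3-dimethyl-5-(triethylsilyloxy)bicyclo[3.1.0]hexan-2-yl]methyl}zinc iodide | CC[Si](CC)(CC)O[C@@]12C[C@]1(C)[C@@H](C[Zn]I)[C@@](C)(COC(C)=O)C2 | intermediate
15 | the same alkyl group on zinc carrying a (trimethylsilyl)methyl second ligand | CC[Si](CC)(CC)O[C@@]12C[C@]1(C)[C@@H](C[Zn]C[Si](C)(C)C)[C@@](C)(COC(C)=O)C2 | intermediate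
16 | [(trimethylsilyl)methyl]zinc alkoxide of the (7R)-allylic carbinol formed from 15 and 13 | CC[Si](CC)(CC)O[C@@]12C[C@]1(C)[C@@H](C[C@@H](O[Zn]C[Si](C)(C)C)/C(C)=C/CC/C(C)=C\CO[Si](C)(C)C(C)(C)C)[C@@](C)(COC(C)=O)C2 | intermediate
17 | (4S,5R,7R,9R,10S)-15-[(tert-butyldimethylsilyl)oxy]-7-hydroxy-2-oxolabda-8(17),13(Z)-dien-19-yl acetate (7α-OH axial, trans-decalin) | C=C1[C@H](O)C[C@H]2[C@@](C)(COC(C)=O)CC(=O)C[C@]2(C)[C@H]1CC/C(C)=C\CO[Si](C)(C)C(C)(C)C | intermediate
18 | (4S,5R,7R,9R,10S)-7,15-dihydroxy-2-oxolabda-8(17),13(Z)-dien-19-yl acetate | C=C1[C@H](O)C[C@H]2[C@@](C)(COC(C)=O)CC(=O)C[C@]2(C)[C@H]1CC/C(C)=C\CO | target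

**Count**
Total steps: 11. Longest linear sequence: 8 steps (1, 2, 3, 4, 5, 6, 10, 11).

**Three steps most likely to fail**

1. Step 10. Residues of the zinc stage may interfere with the iron and copper salts. The C10 radical may be oxidised to the conjugated enone before it cyclises. The C8 radical may cyclise further onto the C13=C14 alkene. Face selection at C7 may be incomplete. Fallback with known chemistry, as separate operations, setting out from 9 and 13: the zinc addition is run alone and quenched with NH4Cl, and the (7R)-carbinol bearing both silyl ethers F1 is isolated, so an imperfect C7 ratio can be corrected by chromatography. Bu4NF/AcOH in THF then removes both silyl groups to give the free cyclopropanol triol F2. Oxidation of the free cyclopropanol with Mn(pic)3 (pic = pyridine-2-carboxylate) and Cu(OAc)2 in DMF is the established entry to ring-expanded β-keto radicals from bicyclic cyclopropanols; it should effect ring expansion, 6-endo cyclisation and alkene formation and rejoin the route at 18.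

2. Step 2. The 1,1-disubstituted alkene binds weakly, so turnover may be slow and face selectivity may erode. Fallback setting out from 4: the stoichiometric Pauson–Khand reaction (Co2(CO)8, then N-methylmorpholine N-oxide, CH2Cl2) gives the racemic enone, that is 5 together with its mirror image, the (3aR)-enone F3. The enantiomers are separated by preparative chromatography on a chiral stationary phase, and the route is rejoined at 5.

3. Step 5. Enolisation may go towards the CH2 next to the quaternary carbon, or the enol oxygen may be alkylated by the neighbouring iodide; after step 6 the wrong enol ether would open to the wrong radical. Fallback setting out from 5, which fixes the enol ether position by construction: RhCl(PPh3)3-catalysed 1,4-hydrosilylation of the enone with Et3SiH gives the bicyclic triethylsilyl enol ether F4. Me3SiI with 2,6-di-tert-butylpyridine in CH2Cl2 opens the tetrahydrofuran at the same CH2 as in step 4 to give the iodide with a primary trimethylsilyl ether F5. K2CO3/MeOH frees the primary alcohol F6, and Ac2O/pyridine gives 8, where the route is rejoined.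

Further compounds
F1 | step 10 | isolated (7R)-carbinol from 15 and 13, triethylsilyl cyclopropyl ether and TBS ether intact | CC[Si](CC)(CC)O[C@@]12C[C@]1(C)[C@@H](C[C@@H](O)/C(C)=C/CC/C(C)=C\CO[Si](C)(C)C(C)(C)C)[C@@](C)(COC(C)=O)C2
F2 | step 10 | free cyclopropanol triol obtained from F1 by removal of both silyl groups | O[C@@]12C[C@]1(C)[C@@H](C[C@@H](O)/C(C)=C/CC/C(C)=C\CO)[C@@](C)(COC(C)=O)C2
F3 | step 2 | (3aR)-3a,6-dimethyl-3a,4-dihydro-1H-cyclopenta[c]furan-5(3H)-one | CC1=C2COC[C@]2(C)CC1=O
F4 | step 5 | triethyl{[(3aS,6aS)-3a,6-dimethyl-3,3a,4,6a-tetrahydro-1H-cyclopenta[c]furan-5-yl]oxy}silane (cis-fused) | CC[Si](CC)(CC)OC1=C(C)[C@H]2COC[C@@]2(C)C1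
F5 | step 5 | triethylsilyl enol ether iodide with the primary alcohol as trimethylsilyl ether | CC[Si](CC)(CC)OC1=C(C)[C@@H](CI)[C@@](C)(CO[Si](C)(C)C)C1
F6 | step 5 | [(1S,5S)-5-(iodomethyl)-1,4-dimethyl-3-(triethylsilyloxy)cyclopent-3-en-1-yl]methanol | CC[Si](CC)(CC)OC1=C(C)[C@@H](CI)[C@@](C)(CO)C1
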